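Start with the easy step: starting material meets partner, in flasks that differ in temperature and nothing else.

common to all: starting material 22 mM; partner 26.4 mM; second substrate 22.0 mM; third substrate 110 mM; protic impurity 1.10 mM; time 1.0 h
- spring: temperature 25 °C
- winter: temperature −15 °C
- summer: temperature 5 °C

    starting material + partner → target (k1 = 2.3 L mol⁻¹ min⁻¹, Ea1 = 63.0 kJ mol⁻¹)
    second substrate + partner → second product (k2 = 1.3 L mol⁻¹ min⁻¹, Ea2 = 68.0 kJ mol⁻¹)
    third substrate + partner → third product (k3 = 0.47 L mol⁻¹ min⁻¹, Ea3 = 69.0 kJ mol⁻¹)
    target → over-reaction product (k4 = 0.069 min⁻¹, Ea4 = 92.0 kJ mol⁻¹)
    second substrate + protic impurity → quenched substrate (k5 = 29 L mol⁻¹ min⁻¹, Ea5 = 45.0 kJ mol⁻¹)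
    (constants at 25 °C)

- constants are those at 25 °C; use the activation energies for any other temperature

1. which flask leads in amount of target, in percent of the starting material charged ("all alike" within 1.5 percentage points) (spring / winter / summer / all alike)
2. how much target is there at the end, in percent of the starting material charged: spring
3. how much target is there at the end, in percent of the starting material charged: winter
4. how much target is there at the end, in percent of the starting material charged: summer

Carry each constant to its flask's temperature with its activation energy, then turn it into a time at the charged amounts. Take the summer flask first, with the main step alone. With partner held at its charge, starting material has a time of 102 min, so the hour would turn 44.3% of it into target.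

Now add the rivals. Second and third substrate draw on the same partner. Hold every substrate at its charge and partner falls in a pseudo-first-order way, with a spending time of one over the sum of each constant times its substrate. In the summer flask that is 52.3 min. If the partner were spent to the end on these terms, the target made, in percent of the starting material charged, would be the spending time over the main-step time, 51.3%. By this reckoning the hour spends 68.2% of the partner, so it now makes 34.9% of the starting material charged, less than the main step alone gave. The protic impurity takes at most 1.10 mM of the 22.0 mM of second substrate, so leave it out.

Then comes the step that carries target away. The target's lifetime at the flask's temperature, one over the over-reaction constant there, is 209 min in the summer flask, longer than the hour. When the hour is short against the lifetime and target is made fairly steadily, a target has waited about half of the hour on average. The share of what was made that has already gone is then about the hour over twice the lifetime, 14.4%, which leaves 29.9% in the summer flask.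

The same clocks serve the other two. In the spring flask the spending time is 7.64 min and the lifetime 14.5 min, both shorter than the hour, so the steady rule does not apply. About 46.4% is made early and then decays for the rest of the hour, leaving 1.25%. In the winter flask the spending time is 479 min and the lifetime 75.9 h, both longer than the hour, and the reckoning gives 6.63%. Your reckoning therefore puts summer ahead.

The forecast also named summer, with 1.3% for spring, 6.4% for winter and 25% for summer, on the grounds that “5 °C converts about 30% with only modest over-reaction”. Its summer figure is lower than your 29.9%.

The simulation gives summer as the leader, with 1.59% in spring, 6.42% in winter and 25.6% in summer.

In the spring flask partner was down to 4.29% of its charge at 0.500 h, with target at 9.49% and over-reaction product at 30.9%, and at 1.00 h these stood at 1.59% and 40.3%. In the summer flask 37% of the partner was still there at 1.00 h, beside 25.6% target and 4.82% over-reaction product, so 15.8% of the two was over-reacted, against the 14.4% reckoned from the lifetime. A flask like winter kept at 10 °C has a target lifetime of 104 min, which gives 29.0%, and it ended with 25.3% target and 11.4% over-reaction product, 31.1% of the two.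

Its constants stand for no real mixture; the result is computed.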